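(All runs come from a simulation for an exercise.)

common to all: left-handed substrate 0.40 M; right-handed substrate 0.40 M; free catalyst 0.80 mM
- spring: solid reagent 0.22 M; run made earlier
- dawn: solid reagent 0.33 M; run made earlier
- flask: solid reagent 0.440 M; time 10 d

- spring (time / d: left-handed product / %): 0.500: 7.0; 1.67: 14.6; 3.00: 16.0; 4.00: 17.9; 6.00: 18.5; 8.00: 19.1; 10.0: 18.2
- dawn (time / d: left-handed product / %): 0.833: 13.5; 1.25: 16.5; 1.67: 17.6; 3.00: 19.5; 4.00: 21.3; 6.00: 21.4; 10.0: 20.3

(each reading ± 1 percentage point)

- elm: doubling the solubility of the solid reagent, all else as stated
- alder: doubling the dissolution coefficient of the solid reagent, all else as stated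
- oak: doubling the amount of free catalyst, all else as stated

- free catalyst is single-handed; left-handed substrate and right-handed substrate are mirror images of each other, charged as a racemate, each of them at the stated concentration
- given per volume of solution although it is solid: solid reagent
- at the start none of the solid reagent is in solution

* left-handed product at 10 d, in percent of the left-handed substrate and right-handed substrate together charged
* the change that raises the amount of left-handed product at 10 d, in percent of the left-handed substrate and right-handed substrate together charged most ("none" if none brings more than 2 percentage points) (elm / alder / oak / none)
* amount of left-handed product at 10 d, in percent of the left-handed substrate and right-handed substrate together charged, after alder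

**Constants first.** Look for one ratio of constants, not a full set. Suppose the free catalyst dies at a rate blind to the substrate, while the left-handed substrate reacts first order in itself, both rates carrying the same catalyst and the same dissolved reagent. Divide one rate by the other: time, catalyst and reagent cancel. Integrate in closed form: ln(charged/left) of left-handed substrate = K × catalyst lost.

**Reading K.** Take dawn's late readings, whose mean is 21.0%, out of the half that is left-handed. Assume dawn's catalyst is dead. Then K = 681 M⁻¹, the capacity: natural logarithm of depletion bought per molar of catalyst lost.

**Second way.** Now treat the reagent as limiting reagent. Spring's late readings average 18.6%, and scaling by charge gives 37.2% for the flask. Test this on dawn: it predicts 27.9%, more than the reading by 6.9 percentage points, with a scatter of 1 point. So the scaling cheats.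

**My reckoning.** The flask charges the same free catalyst as dawn, so, assuming that catalyst dead too, K gives 21.0%, and alder, absent from K, gives the same. Under oak, K gives 33.2%, a gain of 12 points, more than the margin of 2 points.

**The forecast.** It gives 21.2%, 21% after alder, and none as best: “Faster dissolution, higher solubility or more catalyst merely arrive sooner”. We agree on the amounts and part on oak.

**The flask.** The flask gives 22.4% of left-handed product, and 22.4% after alder. Best is oak, up 12 points.

    solid reagent ⇌ partner, rate k1*(cs1 - [partner]) while solid is left; crystals form when [partner] > cs1 (solubility = 0.220 M, k = 1.60 × 10⁻⁴ s⁻¹)
    partner + free catalyst + left-handed substrate → free catalyst + left-handed product (k = 0.0404 M⁻² s⁻¹)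
    partner + free catalyst + right-handed substrate → free catalyst + right-handed product (k = 0.0148 M⁻² s⁻¹)
    partner + free catalyst → spent catalyst (k = 5.43 × 10⁻⁵ M⁻¹ s⁻¹)

**Neighbouring flask.** K put 21.0% on the flask, which holds 22.4% with spent catalyst at >99.9%. Apply the same K to a neighbouring flask, the same recipe but charged with 2.0 × 10⁻⁴ M of free catalyst: it gives 6.37%. That neighbouring flask ends at 6.91% of left-handed product, with spent catalyst at >99.9% and solid reagent still at 32.6% of its charge.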